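**Retrosynthetic overview**

1. The strategy rests on ring A: a fully substituted benzene ring whose six carbons carry, in alternation, oxygen (three phenolic C–O) and carbon (prenyl, the CH2 bridge to ring B, isobutyryl). A 3-alkoxycyclobutenone supplies four of these carbons and a siloxyalkyne the other two.
2. Endgame: the silyl and three methyl ethers are removed last. The ring A C–acyl bond is made by an anionic Fries shift at the one ring A carbon that leaves the key step as CH.
3. Key disconnection: ring A is cut into 5-methyl-1-(triisopropylsilyloxy)hex-4-en-1-yne and the 3-methoxycyclobutenone that carries the ring B CH2 at C-2. The bonds are C(OH)–C(prenyl) and C(OSi)–C(CH2 bridge).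
4. The cyclobutenone comes from a ring B propanoic acid (alkylketene plus 1,1-dimethoxyethene, then loss of methanol). The side chain is attached by Negishi coupling to the iodinated ring B dienone.
5. Ring B comes from 2,4-dimethoxytoluene (Birch reduction, C-acylation, C-prenylation, allylic oxidation), and its one stereocentre is secured by resolution. Order of rings: ring B, the four-membered ring, then ring A.

Key step: step 11

Remark 1: in the ester-to-ynolate homologation the group on the ester carbonyl ends on the alkyne carbon, so the prenyl-substituted siloxyalkyne is made from ethyl 4-methylpent-3-enoate.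

Remark 2: the quaternary carbon of ring B is stereogenic only because one ring arm carries CH3 and the other the CH2 link. This is too remote for reagent control when the C–prenyl bond forms, so it is secured by resolution of dienone 9. The descriptor changes from R (10) to S (11 onward) through CIP priorities only; the spatial arrangement is unchanged.

Abbreviations: RB = (3S)-2,4-dimethoxy-5-methyl-3-(3-methylbut-2-en-1-yl)-3-(2-methylpropanoyl)-6-oxocyclohexa-1,4-dien-1-yl. RBH = the same group with 2,4-dihydroxy in place of 2,4-dimethoxy.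

**Route**

Step 1
Reactants: 1 2,4-dimethoxytoluene
Product: 2 1,5-dimethoxy-2-methylcyclohexa-1,4-diene
Conditions: Li, NH3(l), THF, t-BuOH, −78 → −33 °C
Reagents that add atoms: none
Why: Birch reduction of a 1,3-dimethoxyarene should stop at the 1,4-diene that keeps both methoxy groups and the methyl group on sp2 carbons, which leaves the CH2 between the two enol ether carbons as the future quaternary centre.

Step 2
Reactants: 2 1,5-dimethoxy-2-methylcyclohexa-1,4-diene; 3 N-methoxy-N-methylisobutyramide
Product: 5 1-(2,6-dimethoxy-3-methylcyclohexa-2,5-dien-1-yl)-2-methylpropan-1-one (racemic), via dienyllithium 4 (not isolated)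
Conditions: t-BuLi, THF, −78 °C; then 3, −78 → −20 °C; H2O
Reagents that add atoms: none
Why: The CH2 flanked by both methoxy-bearing carbons is the most acidic position, its pentadienyl-type lithium species reacts at the central carbon, and acylation with the N-methoxy-N-methyl amide (Weinreb ketone synthesis) should deliver the ketone without over-addition.

Step 3
Reactants: 5 1-(2,6-dimethoxy-3-methylcyclohexa-2,5-dien-1-yl)-2-methylpropan-1-one; 6 1-bromo-3-methylbut-2-ene (prenyl bromide)
Product: 8 1-[2,6-dimethoxy-3-methyl-1-(3-methylbut-2-en-1-yl)cyclohexa-2,5-dien-1-yl]-2-methylpropan-1-one (racemic), via lithium dienolate 7 (not isolated)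
Conditions: lithium diisopropylamide (LDA), THF, −78 °C; then 6, −78 → 0 °C
Reagents that add atoms: none
Why: LDA removes the doubly allylic α-proton and the cross-conjugated dienolate should be C-alkylated at the ring carbon by the allylic bromide (enolate alkylation of the kind used in Birch reductive alkylations), which creates the quaternary carbon in racemic form.

Step 4
Reactants: 8 1-[2,6-dimethoxy-3-methyl-1-(3-methylbut-2-en-1-yl)cyclohexa-2,5-dien-1-yl]-2-methylpropan-1-one
Product: 9 3,5-dimethoxy-2-methyl-4-(3-methylbut-2-en-1-yl)-4-(2-methylpropanoyl)cyclohexa-2,5-dien-1-one (racemic)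
Conditions: t-BuOOH, pyridinium dichromate (C5H5NH)2Cr2O7 (0.2 equiv), Celite, benzene, 20 °C
Reagents that add atoms: tert-butyl hydroperoxide, CC(C)(C)OO
Why: Chromium-catalysed allylic oxidation with the hydroperoxide should attack the doubly allylic ring CH2 between the two enol ether double bonds, and because the opposite ring carbon is quaternary the product can only be the cross-conjugated 3,5-dimethoxy dienone.

Step 5
Reactants: 9 3,5-dimethoxy-2-methyl-4-(3-methylbut-2-en-1-yl)-4-(2-methylpropanoyl)cyclohexa-2,5-dien-1-one (racemic)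
Product: 10 (4R)-3,5-dimethoxy-2-methyl-4-(3-methylbut-2-en-1-yl)-4-(2-methylpropanoyl)cyclohexa-2,5-dien-1-one
Conditions: preparative SFC, amylose tris(3,5-dimethylphenylcarbamate) on silica, CO2/MeOH, 35 °C
Reagents that add atoms: none
Why: Resolution by chromatography on a chiral stationary phase should separate the enantiomers of this robust, UV-active dienone, and the absolute configuration is to be confirmed by anomalous-dispersion X-ray analysis of iodide 11.

Step 6
Reactants: 10 (4R)-3,5-dimethoxy-2-methyl-4-(3-methylbut-2-en-1-yl)-4-(2-methylpropanoyl)cyclohexa-2,5-dien-1-one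
Product: 11 (4S)-2-iodo-3,5-dimethoxy-6-methyl-4-(3-methylbut-2-en-1-yl)-4-(2-methylpropanoyl)cyclohexa-2,5-dien-1-one
Conditions: NIS, MeCN, 0 → 20 °C, dark
Reagents that add atoms: N-iodosuccinimide, O=C1CCC(=O)N1I
Why: Electrophilic α-iodination of the vinylogous ester at its only remaining ring CH should outpace attack on the less nucleophilic trisubstituted alkene.

Step 7
Reactants: 11 (4S)-2-iodo-3,5-dimethoxy-6-methyl-4-(3-methylbut-2-en-1-yl)-4-(2-methylpropanoyl)cyclohexa-2,5-dien-1-one; 12 (3-ethoxy-3-oxopropyl)zinc bromide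
Product: 13 ethyl 3-(RB)propanoate
Conditions: Pd(OAc)2 (5 mol%), 2-dicyclohexylphosphino-2',6'-dimethoxybiphenyl (10 mol%), THF, 20 → 45 °C
Reagents that add atoms: none
Why: Negishi coupling of the α-iodo enone with the ester-bearing alkylzinc halide should form the sp2–sp3 bond under neutral conditions that leave both ketones and the enol ethers untouched.

Step 8
Reactants: 13 ethyl 3-(RB)propanoate
Product: 14 3-(RB)propanoic acid
Conditions: LiOH, THF/H2O, 0 °C; then dilute HCl to pH 4, 0 °C
Reagents that add atoms: lithium hydroxide, [Li+].[OH-]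
Why: Saponification of the unhindered primary ethyl ester at 0 °C should be much faster than hydroxide attack on the hindered vinylogous esters or on the ketone beside the quaternary carbon.

Step 9
Reactants: 14 3-(RB)propanoic acid; 15 1,1-dimethoxyethene
Product: 19 3-methoxy-2-(RB-methyl)cyclobut-2-en-1-one, via acid chloride 16 (not isolated), via alkylketene 17 (not isolated), via dimethoxycyclobutanone 18 (not isolated)
Conditions: 1-chloro-N,N,2-trimethylprop-1-en-1-amine, CH2Cl2, 0 → 20 °C; then 15 (5 equiv), Et3N (slow addition), 0 → 20 °C; then silica gel, 20 °C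
Reagents that add atoms: none
Why: Neutral chlorination gives the acid chloride, triethylamine dehydrochlorinates it to the alkylketene, the electron-rich ketene acetal traps it in a [2+2] cycloaddition in which the ketene carbonyl carbon bonds to the acetal CH2, and β-elimination of methanol then gives the 2-substituted 3-methoxycyclobutenone.

Step 10
Reactants: 20 ethyl 4-methylpent-3-enoate; 21 triisopropylsilyl trifluoromethanesulfonate
Product: 24 5-methyl-1-[(triisopropylsilyl)oxy]hex-4-en-1-yne, via dibromo enolate 22 (not isolated), via lithium ynolate 23 (not isolated)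
Conditions: CH2Br2, lithium 2,2,6,6-tetramethylpiperidide, THF, −78 °C; then 20; then LiN(SiMe3)2; then n-BuLi, −78 → 0 °C; then 21, −78 → 0 °C
Reagents that add atoms: dibromomethane, BrCBr
Why: In the Kowalski ester homologation dibromomethyllithium adds to the ester, the dibromo ketone enolate undergoes bromine–lithium exchange and 1,2-shift to the ynolate, and the bulky silyl triflate should silylate it on oxygen.

Step 11
Reactants: 19 3-methoxy-2-(RB-methyl)cyclobut-2-en-1-one; 24 5-methyl-1-[(triisopropylsilyl)oxy]hex-4-en-1-yne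
Product: 29 5-methoxy-2-(3-methylbut-2-en-1-yl)-4-(RB-methyl)-3-[(triisopropylsilyl)oxy]phenol, via vinylketene 25 (not isolated), via vinylcyclobutenone 26 (not isolated), via dienylketene 27 (not isolated), via cyclohexadienone 28 (not isolated)
Conditions: toluene, 100 °C, sealed vessel, argon (24, 1.3 equiv)
Reagents that add atoms: none
Why: Heating opens the cyclobutenone by a conrotatory 4π electrocyclic reaction to vinylketene 25, whose carbonyl carbon bonds to the nucleophilic, prenyl-bearing carbon of the polarised siloxyalkyne in a [2+2] cycloaddition that gives vinylcyclobutenone 26 (bonds C(=O)–C(prenyl) and C(OSi)–C(CH2)). A second 4π opening gives dienylketene 27, which closes ring A by a thermal disrotatory 6π electrocyclisation (six-membered carbocycle) to cyclohexadienone 28, and tautomerisation gives phenol 29. The closest known reaction type is the Danheiser benzannulation of cyclobutenones with siloxyalkynes; the 3-methoxy group only adds the third oxygen, so that ring A emerges with OH, OSi and OMe on alternate carbons and one free CH. No stereocentre is formed, and the quaternary carbon of ring B should not be touched because the conditions are neutral and a Cope shift of its prenyl group would have to bond the dimethyl-substituted terminus to a fully substituted ring carbon. The step needs regioselectivity in the ketene–alkyne cycloaddition, which the oxygen polarisation of the ynol ether secures, and chemoselectivity for the alkyne, which is secured because ring B is present only as neutral tetrasubstituted vinylogous esters that neither protonate the ynol ether nor act as ketenophiles. Release of the strain of two four-membered rings and aromatisation drive the cascade.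

Step 12
Reactants: 29 5-methoxy-2-(3-methylbut-2-en-1-yl)-4-(RB-methyl)-3-[(triisopropylsilyl)oxy]phenol
Product: 30 6-iodo-5-methoxy-2-(3-methylbut-2-en-1-yl)-4-(RB-methyl)-3-[(triisopropylsilyl)oxy]phenol
Conditions: NIS, CH2Cl2, −40 °C
Reagents that add atoms: N-iodosuccinimide, O=C1CCC(=O)N1I
Why: Electrophilic aromatic iodination at the only free ring position, which is ortho to the phenol, ortho to the methoxy group and para to the siloxy group, should be fast enough at −40 °C to precede iodoetherification of the ortho-prenyl phenol.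

Step 13
Reactants: 30 6-iodo-5-methoxy-2-(3-methylbut-2-en-1-yl)-4-(RB-methyl)-3-[(triisopropylsilyl)oxy]phenol; 31 2-methylpropanoyl chloride
Product: 32 6-iodo-5-methoxy-2-(3-methylbut-2-en-1-yl)-4-(RB-methyl)-3-[(triisopropylsilyl)oxy]phenyl 2-methylpropanoate
Conditions: Et3N, 4-dimethylaminopyridine (cat.), CH2Cl2, 0 °C
Reagents that add atoms: none
Why: Nucleophile-catalysed O-acylation (esterification) of the hindered phenol places the isobutyryl group on the oxygen next to the iodinated carbon.

Step 14
Reactants: 32 6-iodo-5-methoxy-2-(3-methylbut-2-en-1-yl)-4-(RB-methyl)-3-[(triisopropylsilyl)oxy]phenyl 2-methylpropanoate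
Product: 34 1-{2-hydroxy-6-methoxy-3-(3-methylbut-2-en-1-yl)-5-(RB-methyl)-4-[(triisopropylsilyl)oxy]phenyl}-2-methylpropan-1-one, via aryllithium 33 (not isolated)
Conditions: n-BuLi (1.05 equiv), THF, −100 → −78 °C; then H2O
Reagents that add atoms: none
Why: Iodine–lithium exchange at −100 °C should be faster than addition of n-BuLi to the ester or to the hindered ring B carbonyl groups, and the ortho-lithiated aryl ester then undergoes the anionic Fries rearrangement (1,3 O→C acyl shift) to the ortho-hydroxyaryl ketone.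

Step 15
Reactants: 34 1-{2-hydroxy-6-methoxy-3-(3-methylbut-2-en-1-yl)-5-(RB-methyl)-4-[(triisopropylsilyl)oxy]phenyl}-2-methylpropan-1-one
Product: 35 1-{2,6-dihydroxy-3-(3-methylbut-2-en-1-yl)-5-(RBH-methyl)-4-[(triisopropylsilyl)oxy]phenyl}-2-methylpropan-1-one
Conditions: BCl3, 2,6-di-tert-butyl-4-methylpyridine, CH2Cl2, −78 → −30 °C; then H2O
Reagents that add atoms: none
Why: Lewis acid ether cleavage with BCl3 should remove the aryl methyl group through the chelate with the adjacent ketone and the two vinylogous methyl esters of ring B through their O-complexes, while the siloxy group and the boron chelate keep both oxygens next to the ring A prenyl group blocked against chroman formation.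

Step 16
Reactants: 35 1-{2,6-dihydroxy-3-(3-methylbut-2-en-1-yl)-5-(RBH-methyl)-4-[(triisopropylsilyl)oxy]phenyl}-2-methylpropan-1-one
Product: 36 1-[2,4,6-trihydroxy-3-(3-methylbut-2-en-1-yl)-5-(RBH-methyl)phenyl]-2-methylpropan-1-one (CNP0191741.1)
Conditions: Bu4NF, AcOH, THF, 0 °C
Reagents that add atoms: none
Why: Fluoride-induced cleavage of the aryl silyl ether (desilylation), buffered with acetic acid so that the acidic polyphenol is not exposed to strong base, should release the target without touching the quaternary stereocentre.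

**Compound list**

1 | 2,4-dimethoxytoluene | Cc1ccc(OC)cc1OC | starting material
2 | 1,5-dimethoxy-2-methylcyclohexa-1,4-diene | COC1=C(C)CC=C(OC)C1 | intermediate
3 | N-methoxy-N-methylisobutyramide (N-methoxy-N,2-dimethylpropanamide) | CC(C)C(=O)N(C)OC | starting material
4 | (2,6-dimethoxy-3-methylcyclohexa-2,5-dien-1-yl)lithium | [Li]C1C(OC)=C(C)CC=C1OC | intermediate
5 | 1-(2,6-dimethoxy-3-methylcyclohexa-2,5-dien-1-yl)-2-methylpropan-1-one (racemic) | CC(C)C(=O)C1C(OC)=C(C)CC=C1OC | intermediate
6 | 1-bromo-3-methylbut-2-ene (prenyl bromide) | CC(C)=CCBr | starting material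
7 | lithium dienolate of 5 | CC(C)C(O[Li])=C1C(OC)=C(C)CC=C1OC | intermediate
8 | 1-[2,6-dimethoxy-3-methyl-1-(3-methylbut-2-en-1-yl)cyclohexa-2,5-dien-1-yl]-2-methylpropan-1-one (racemic) | CC(C)C(=O)C1(CC=C(C)C)C(OC)=C(C)CC=C1OC | intermediate
9 | 3,5-dimethoxy-2-methyl-4-(3-methylbut-2-en-1-yl)-4-(2-methylpropanoyl)cyclohexa-2,5-dien-1-one (racemic) | CC(C)C(=O)C1(CC=C(C)C)C(OC)=CC(=O)C(C)=C1OC | intermediate
10 | (4R)-3,5-dimethoxy-2-methyl-4-(3-methylbut-2-en-1-yl)-4-(2-methylpropanoyl)cyclohexa-2,5-dien-1-one | C1=C(OC)[C@@](CC=C(C)C)(C(=O)C(C)C)C(OC)=C(C)C1=O | intermediate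
11 | (4S)-2-iodo-3,5-dimethoxy-6-methyl-4-(3-methylbut-2-en-1-yl)-4-(2-methylpropanoyl)cyclohexa-2,5-dien-1-one | IC1=C(OC)[C@@](CC=C(C)C)(C(=O)C(C)C)C(OC)=C(C)C1=O | intermediate
12 | (3-ethoxy-3-oxopropyl)zinc bromide | CCOC(=O)CC[Zn]Br | starting material
13 | ethyl 3-(RB)propanoate | CCOC(=O)CCC1=C(OC)[C@@](CC=C(C)C)(C(=O)C(C)C)C(OC)=C(C)C1=O | intermediate
14 | 3-(RB)propanoic acid | OC(=O)CCC1=C(OC)[C@@](CC=C(C)C)(C(=O)C(C)C)C(OC)=C(C)C1=O | intermediate
15 | 1,1-dimethoxyethene | C=C(OC)OC | starting material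
16 | 3-(RB)propanoyl chloride | ClC(=O)CCC1=C(OC)[C@@](CC=C(C)C)(C(=O)C(C)C)C(OC)=C(C)C1=O | intermediate
17 | 3-(RB)prop-1-en-1-one (alkylketene) | O=C=CCC1=C(OC)[C@@](CC=C(C)C)(C(=O)C(C)C)C(OC)=C(C)C1=O | intermediate
18 | 3,3-dimethoxy-2-(RB-methyl)cyclobutan-1-one (epimers at C-2) | COC1(OC)CC(=O)C1CC2=C(OC)[C@@](CC=C(C)C)(C(=O)C(C)C)C(OC)=C(C)C2=O | intermediate
19 | 3-methoxy-2-(RB-methyl)cyclobut-2-en-1-one | COC1=C(CC2=C(OC)[C@@](CC=C(C)C)(C(=O)C(C)C)C(OC)=C(C)C2=O)C(=O)C1 | intermediate
20 | ethyl 4-methylpent-3-enoate | CCOC(=O)CC=C(C)C | starting material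
21 | triisopropylsilyl trifluoromethanesulfonate | CC(C)[Si](OS(=O)(=O)C(F)(F)F)(C(C)C)C(C)C | starting material
22 | lithium enolate of 1,1-dibromo-5-methylhex-4-en-2-one | CC(C)=CCC(O[Li])=C(Br)Br | intermediate
23 | lithium 5-methylhex-4-en-1-yn-1-olate | CC(C)=CCC#CO[Li] | intermediate
24 | 5-methyl-1-[(triisopropylsilyl)oxy]hex-4-en-1-yne | CC(C)=CCC#CO[Si](C(C)C)(C(C)C)C(C)C | intermediate
25 | 3-methoxy-2-(RB-methyl)buta-1,3-dien-1-one (vinylketene) | O=C=C(CC1=C(OC)[C@@](CC=C(C)C)(C(=O)C(C)C)C(OC)=C(C)C1=O)C(OC)=C | intermediate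
26 | 4-(1-methoxyethenyl)-2-(3-methylbut-2-en-1-yl)-4-(RB-methyl)-3-[(triisopropylsilyl)oxy]cyclobut-2-en-1-one (epimers at C-4) | O=C1C(CC=C(C)C)=C(O[Si](C(C)C)(C(C)C)C(C)C)C1(CC2=C(OC)[C@@](CC=C(C)C)(C(=O)C(C)C)C(OC)=C(C)C2=O)C(OC)=C | intermediate
27 | (3E)-5-methoxy-2-(3-methylbut-2-en-1-yl)-4-(RB-methyl)-3-[(triisopropylsilyl)oxy]hexa-1,3,5-trien-1-one (dienylketene) | O=C=C(CC=C(C)C)/C(O[Si](C(C)C)(C(C)C)C(C)C)=C(/CC1=C(OC)[C@@](CC=C(C)C)(C(=O)C(C)C)C(OC)=C(C)C1=O)C(OC)=C | intermediate
28 | 5-methoxy-2-(3-methylbut-2-en-1-yl)-4-(RB-methyl)-3-[(triisopropylsilyl)oxy]cyclohexa-2,4-dien-1-one | O=C1CC(OC)=C(CC2=C(OC)[C@@](CC=C(C)C)(C(=O)C(C)C)C(OC)=C(C)C2=O)C(O[Si](C(C)C)(C(C)C)C(C)C)=C1CC=C(C)C | intermediate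
29 | 5-methoxy-2-(3-methylbut-2-en-1-yl)-4-(RB-methyl)-3-[(triisopropylsilyl)oxy]phenol | CC(C)=CCc1c(O[Si](C(C)C)(C(C)C)C(C)C)c(CC2=C(OC)[C@@](CC=C(C)C)(C(=O)C(C)C)C(OC)=C(C)C2=O)c(OC)cc1O | intermediate
30 | 6-iodo-5-methoxy-2-(3-methylbut-2-en-1-yl)-4-(RB-methyl)-3-[(triisopropylsilyl)oxy]phenol | CC(C)=CCc1c(O[Si](C(C)C)(C(C)C)C(C)C)c(CC2=C(OC)[C@@](CC=C(C)C)(C(=O)C(C)C)C(OC)=C(C)C2=O)c(OC)c(I)c1O | intermediate
31 | 2-methylpropanoyl chloride | CC(C)C(Cl)=O | starting material
32 | 6-iodo-5-methoxy-2-(3-methylbut-2-en-1-yl)-4-(RB-methyl)-3-[(triisopropylsilyl)oxy]phenyl 2-methylpropanoate | CC(C)=CCc1c(O[Si](C(C)C)(C(C)C)C(C)C)c(CC2=C(OC)[C@@](CC=C(C)C)(C(=O)C(C)C)C(OC)=C(C)C2=O)c(OC)c(I)c1OC(=O)C(C)C | intermediate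
33 | {2-methoxy-6-[(2-methylpropanoyl)oxy]-5-(3-methylbut-2-en-1-yl)-3-(RB-methyl)-4-[(triisopropylsilyl)oxy]phenyl}lithium | CC(C)=CCc1c(O[Si](C(C)C)(C(C)C)C(C)C)c(CC2=C(OC)[C@@](CC=C(C)C)(C(=O)C(C)C)C(OC)=C(C)C2=O)c(OC)c([Li])c1OC(=O)C(C)C | intermediate
34 | 1-{2-hydroxy-6-methoxy-3-(3-methylbut-2-en-1-yl)-5-(RB-methyl)-4-[(triisopropylsilyl)oxy]phenyl}-2-methylpropan-1-one | CC(C)=CCc1c(O[Si](C(C)C)(C(C)C)C(C)C)c(CC2=C(OC)[C@@](CC=C(C)C)(C(=O)C(C)C)C(OC)=C(C)C2=O)c(OC)c(C(=O)C(C)C)c1O | intermediate
35 | 1-{2,6-dihydroxy-3-(3-methylbut-2-en-1-yl)-5-(RBH-methyl)-4-[(triisopropylsilyl)oxy]phenyl}-2-methylpropan-1-one | CC(C)=CCc1c(O[Si](C(C)C)(C(C)C)C(C)C)c(CC2=C(O)[C@@](CC=C(C)C)(C(=O)C(C)C)C(O)=C(C)C2=O)c(O)c(C(=O)C(C)C)c1O | intermediate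
36 | 1-[2,4,6-trihydroxy-3-(3-methylbut-2-en-1-yl)-5-(RBH-methyl)phenyl]-2-methylpropan-1-one (CNP0191741.1) | CC(C)=CCc1c(O)c(CC2=C(O)[C@@](CC=C(C)C)(C(=O)C(C)C)C(O)=C(C)C2=O)c(O)c(C(=O)C(C)C)c1O | target

**Step count and risks**

Total step count: 16. Longest linear sequence: 15 steps (steps 1 to 9, then 11 to 16); step 10 is the one-step branch to the siloxyalkyne.

Most likely to fail, first: step 11. The methoxy-stabilised cyclobutenone may open only at a temperature at which the vinylketene dimerises or esterifies the product phenol. At that temperature the ring B prenyl group may also begin to migrate (Cope shift, then ether formation and aromatisation), which would erode the stereocentre. The fallback gives up the benzannulation for a biomimetic methylene bridging and sets out from dienone 10. Both methyl enol ethers of 10 are cleaved with BCl3 to (4R)-3,5-dihydroxy-2-methyl-4-(3-methylbut-2-en-1-yl)-4-(2-methylpropanoyl)cyclohexa-2,5-dien-1-one F1. Separately, commercial 2-methyl-1-(2,4,6-trihydroxyphenyl)propan-1-one is C-prenylated (prenyl bromide, aqueous KOH) to 2-methyl-1-[2,4,6-trihydroxy-3-(3-methylbut-2-en-1-yl)phenyl]propan-1-one F2. Aminomethylation of F2 with dimethylmethylideneammonium iodide gives the Mannich base 1-{3-[(dimethylamino)methyl]-2,4,6-trihydroxy-5-(3-methylbut-2-en-1-yl)phenyl}-2-methylpropan-1-one F3. Warming F3 with F1 should expel dimethylamine, and conjugate addition of the ring B enol to the resulting ortho-quinone methide would come back to the route at target 36.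

Second: step 9. The acid chloride or the ketene may be captured by the neighbouring vinylogous ester oxygen, the ketene may dimerise, or the zwitterionic adduct with the ketene acetal may open to an acyclic acylation product instead of closing the four-membered ring. The fallback reverses the roles of the two-carbon partners and sets out from iodide 11. Stille coupling with (tributylstannyl)methanol (Pd(PPh3)4) gives (4S)-2-(hydroxymethyl)-3,5-dimethoxy-6-methyl-4-(3-methylbut-2-en-1-yl)-4-(2-methylpropanoyl)cyclohexa-2,5-dien-1-one F4. CBr4 and PPh3 convert F4 into (4S)-2-(bromomethyl)-3,5-dimethoxy-6-methyl-4-(3-methylbut-2-en-1-yl)-4-(2-methylpropanoyl)cyclohexa-2,5-dien-1-one F5. Copper-mediated substitution with lithium methoxyacetylide (CuI) gives (4S)-3,5-dimethoxy-2-(3-methoxyprop-2-yn-1-yl)-6-methyl-4-(3-methylbut-2-en-1-yl)-4-(2-methylpropanoyl)cyclohexa-2,5-dien-1-one F6. A [2+2] cycloaddition of F6 with ketene, CH2=C=O, has the same regiochemistry and comes back to the route at cyclobutenone 19.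

Third: step 14. n-BuLi may add to the ring B carbonyl groups or to the ester before iodine–lithium exchange is complete, or the aryllithium may be protonated before the acyl shift. The fallback replaces the intramolecular anionic shift by a metal-catalysed intermolecular acylation and sets out from iodo ester 32. Nickel-catalysed reductive coupling with 2-methylpropanoyl chloride 31 (NiCl2·MeOCH2CH2OMe, 4,4'-di-tert-butyl-2,2'-bipyridine, Zn, N,N-dimethylacetamide) gives 6-methoxy-3-(3-methylbut-2-en-1-yl)-2-(2-methylpropanoyl)-5-(RB-methyl)-4-[(triisopropylsilyl)oxy]phenyl 2-methylpropanoate F7. Methanolysis of the aryl ester of F7 (K2CO3, MeOH) comes back to the route at hydroxy ketone 34.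

**Further compounds**

F1 | step 11 | (4R)-3,5-dihydroxy-2-methyl-4-(3-methylbut-2-en-1-yl)-4-(2-methylpropanoyl)cyclohexa-2,5-dien-1-one | C1=C(O)[C@@](CC=C(C)C)(C(=O)C(C)C)C(O)=C(C)C1=O
F2 | step 11 | 2-methyl-1-[2,4,6-trihydroxy-3-(3-methylbut-2-en-1-yl)phenyl]propan-1-one | CC(C)=CCc1c(O)cc(O)c(C(=O)C(C)C)c1O
F3 | step 11 | 1-{3-[(dimethylamino)methyl]-2,4,6-trihydroxy-5-(3-methylbut-2-en-1-yl)phenyl}-2-methylpropan-1-one | CC(C)=CCc1c(O)c(CN(C)C)c(O)c(C(=O)C(C)C)c1O
F4 | step 9 | (4S)-2-(hydroxymethyl)-3,5-dimethoxy-6-methyl-4-(3-methylbut-2-en-1-yl)-4-(2-methylpropanoyl)cyclohexa-2,5-dien-1-one | OCC1=C(OC)[C@@](CC=C(C)C)(C(=O)C(C)C)C(OC)=C(C)C1=O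
F5 | step 9 | (4S)-2-(bromomethyl)-3,5-dimethoxy-6-methyl-4-(3-methylbut-2-en-1-yl)-4-(2-methylpropanoyl)cyclohexa-2,5-dien-1-one | BrCC1=C(OC)[C@@](CC=C(C)C)(C(=O)C(C)C)C(OC)=C(C)C1=O
F6 | step 9 | (4S)-3,5-dimethoxy-2-(3-methoxyprop-2-yn-1-yl)-6-methyl-4-(3-methylbut-2-en-1-yl)-4-(2-methylpropanoyl)cyclohexa-2,5-dien-1-one | COC#CCC1=C(OC)[C@@](CC=C(C)C)(C(=O)C(C)C)C(OC)=C(C)C1=O
F7 | step 14 | 6-methoxy-3-(3-methylbut-2-en-1-yl)-2-(2-methylpropanoyl)-5-(RB-methyl)-4-[(triisopropylsilyl)oxy]phenyl 2-methylpropanoate | CC(C)=CCc1c(O[Si](C(C)C)(C(C)C)C(C)C)c(CC2=C(OC)[C@@](CC=C(C)C)(C(=O)C(C)C)C(OC)=C(C)C2=O)c(OC)c(C(=O)C(C)C)c1OC(=O)C(C)C
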